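**Plan**
- Numbering is that of the germacrane skeleton: carbocycle C1–C10; lactone C6–O–C12(=O)–C11(=C13)–C7; ether C5–O–C10; C14 = CH3 on C10; C15 = CH2OAc on C4.
- Cuts: the C8 and C15 esters; C11=C13 (Mannich); C1=C2 (RCM, ring B); C8=C9 (RCM, ring A, then re-oxygenated at C8); C10–O (Pd allylic etherification); C4–C5 (aldol); C7–C8 (cuprate).
- Forward: butenolide → lactone with C7 vinyl → aldol adduct (C3–C6) → C5–O–C10 ether → ring A → ring B (inside–outside) → methylene lactone and esters.
- Stereochemistry: C6 from the chiral pool; C7 by anti cuprate addition; C4/C5 from the oxazolidinone; C10 from the Pd ligand; C8 by equatorial hydride attack; C3 by chelation-controlled reduction.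
- Feature used by the key step: C10 carries CH3, the ether O and two arms (C9–C8 and C1), i.e. an isoprene unit O–C(CH3)(CH=CH2)(CH2OH). Its configuration can therefore be set by a catalyst independently of C5, which a trans ether bridge requires; bridging a preformed ring would give the cis bridge.

Key step: step 6

Remark (assumption): as written, the descriptors at C5 and C10 place the two C–O bonds of the ether on opposite faces of the C1–C10 ring (trans-bridged, inside–outside 11-oxabicyclo[4.4.1]undecane, H-5 inside); the route is planned for exactly this diastereomer.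

Abbreviations: TES = triethylsilyl; PMB = 4-methoxybenzyl; PMP = 4-methoxyphenyl; Xc = (R)-4-benzyl-2-oxooxazolidin-3-yl.

**Route**

Step 1
Reactants: 1 (S)-5-(hydroxymethyl)furan-2(5H)-one
Product: 2 (S)-5-[(triethylsilyloxy)methyl]furan-2(5H)-one
Conditions: TESCl, imidazole, CH2Cl2, 0 °C
Reagents that add atoms: chlorotriethylsilane CC[Si](Cl)(CC)CC
Why: Silylation of the primary alcohol; the butenolide stereocentre (C6) is not touched.

Step 2
Reactants: 2 (S)-5-[(triethylsilyloxy)methyl]furan-2(5H)-one
Product: 3 (4R,5S)-5-[(triethylsilyloxy)methyl]-4-vinyldihydrofuran-2(3H)-one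
Conditions: CH2=CHMgBr, CuBr·SMe2 (20 mol%), THF, −78 °C; H2O quench
Reagents that add atoms: vinylmagnesium bromide C=C[Mg]Br
Why: Copper-catalysed conjugate addition to the γ-substituted butenolide takes place anti to the C5 substituent, so C7 is set trans to C6 (the H-6/H-7 trans relationship of the lactone).

Step 3
Reactants: 3 (4R,5S)-5-[(triethylsilyloxy)methyl]-4-vinyldihydrofuran-2(3H)-one
Product: 5 (2S,3R)-5-oxo-3-vinyltetrahydrofuran-2-carbaldehyde, via alkoxysulfonium chloride 4 (not isolated)
Conditions: (COCl)2, DMSO, CH2Cl2, −78 → −40 °C; then Et3N, −78 °C → rt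
Reagents that add atoms: none
Why: Under Swern conditions the activated sulfoxide cleaves a primary triethylsilyl ether at oxygen and oxidises it in the same pot, so no separate deprotection is needed; the aldehyde is used crude to avoid epimerisation at C6.

Step 4
Reactants: 6 3-[(4-methoxybenzyl)oxy]propanoic acid; 7 (R)-4-benzyloxazolidin-2-one
Product: 9 (R)-4-benzyl-3-{3-[(4-methoxybenzyl)oxy]propanoyl}oxazolidin-2-one, via pivalic mixed anhydride 8 (not isolated)
Conditions: PivCl, Et3N, THF, −20 °C; then 7, LiCl, rt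
Reagents that add atoms: none
Why: N-Acylation of the oxazolidinone through the pivalic mixed anhydride, the standard preparation of Evans imides.

Step 5
Reactants: 9 (R)-4-benzyl-3-{3-[(4-methoxybenzyl)oxy]propanoyl}oxazolidin-2-one; 5 (2S,3R)-5-oxo-3-vinyltetrahydrofuran-2-carbaldehyde
Product: 11 (R)-4-benzyl-3-[(2R,3R)-3-hydroxy-2-{[(4-methoxybenzyl)oxy]methyl}-3-[(2S,3R)-5-oxo-3-vinyltetrahydrofuran-2-yl]propanoyl]oxazolidin-2-one, via Z-dibutylboron enolate 10 (not isolated)
Conditions: Bu2BOTf, iPr2NEt, CH2Cl2, −78 → 0 °C; then 5, −78 → 0 °C; pH 7 buffer, MeOH, H2O2, 0 °C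
Reagents that add atoms: none
Why: Evans syn-aldol reaction: the Z-boron enolate reacts through a Zimmerman–Traxler chair on the face dictated by the (R)-benzyl auxiliary, forming C4–C5 and setting C4 and C5 (2,3-syn), which with the resident C6 gives the 5,6-anti oxygen pattern of the target.

Step 6
Reactants: 11 aldol adduct (free C5–OH); 12 rac-2-methyl-2-vinyloxirane
Product: 13 (R)-4-benzyl-3-[(2R,3R)-3-{[(2S)-1-hydroxy-2-methylbut-3-en-2-yl]oxy}-2-{[(4-methoxybenzyl)oxy]methyl}-3-[(2S,3R)-5-oxo-3-vinyltetrahydrofuran-2-yl]propanoyl]oxazolidin-2-one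
Conditions: Pd2(dba)3·CHCl3 (2.5 mol%), (R,R)-DACH-phenyl Trost ligand (7.5 mol%), Et3B (5 mol%), CH2Cl2, rt, slow addition of 12
Reagents that add atoms: none
Why: Pd(0) ionises either enantiomer of 12 to a π-allyl complex bearing an alkoxide, Et3B links that alkoxide to the C5 hydroxyl of 11 as a borate, and the oxygen is delivered within this complex to the adjacent fully substituted allyl terminus (Tsuji–Trost allylic etherification of a vinyl epoxide). The closest known reaction type is the Pd/boron-catalysed dynamic kinetic asymmetric addition of alcohol pronucleophiles to isoprene monoepoxide, which gives 2-alkoxy-2-methylbut-3-en-1-ols. No ring is closed: the step joins O5 to C10 at the most hindered bond of the target and creates C10, whose configuration (S in 13, the C10 of the target) should be set by the (R,R) ligand because the diastereomeric π-allyl complexes interconvert faster than they are attacked, so it does not depend on C4–C7. Since C5 comes from the aldol and C10 from the ligand, the C5 side chain and the two C10 arms can be placed trans across the ether oxygen, which a ring-bridging etherification could not do (the antipodal ligand would give the cis-bridged series). The step needs branched over linear regioselectivity, secured by the boron tether to the neighbouring alkoxide, and reaction at the secondary C5 hydroxyl instead of the primary hydroxyl of the product, favoured by slow addition of 12 and the neopentyl position of that product hydroxyl. The product carries the two handles used later: the vinyl group (C9=C8) for ring A and the CH2OH group (C1) for ring B.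

Step 7
Reactants: 13 C5–O–C10 ether with C7 vinyl and C10 vinyl
Product: 14 ring-A oxepene: γ-lactone trans-fused at C6–C7 to the ring O–C5–C6–C7–C8=C9–C10; C10 bears CH3 and CH2OH (C1); C5 bears (R)-CH(CH2OPMB)C(=O)Xc
Conditions: Hoveyda–Grubbs II (10 mol%), toluene (5 mM), 80 °C
Reagents that add atoms: none
Why: Ring-closing metathesis of the only two alkenes closes the seven-membered ring A as the cis C8=C9 alkene; the trans fusion to the lactone is already fixed by C6 and C7.

Step 8
Reactants: 14 ring-A oxepene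
Product: 16 C1,C8-diol (14 with C8–OH and C9H2; C8–OH drawn on the face opposite the C10 methyl), via bis-9-BBN adduct 15 (not isolated)
Conditions: 9-BBN (3.5 equiv), THF, 0 → 60 °C; then H2O2, aq. NaOAc, 0 °C → rt
Reagents that add atoms: hydrogen peroxide OO
Why: Hydroboration–oxidation: the free hydroxyl is first converted into its B-alkoxy-9-BBN derivative and the bulky borane then adds to C8, the alkene carbon remote from the fully substituted C10; the C8 configuration formed here is erased in step 9.

Step 9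
Reactants: 16 C1,C8-diol
Product: 17 C8-keto C1-aldehyde (16 with C8=O and C10–CHO)
Conditions: Dess–Martin periodinane, CH2Cl2, rt
Reagents that add atoms: none
Why: Dess–Martin oxidation of both hydroxyls under non-basic conditions, so that the β-acyloxy ketone neither eliminates the C6 oxygen nor epimerises at C7.

Step 10
Reactants: 17 C8-keto C1-aldehyde
Product: 18 C8 ketone with C10 vinyl (17 with C10–CH=CH2)
Conditions: CH2I2, Zn, Ti(OiPr)4, THF, rt
Reagents that add atoms: diiodomethane ICI
Why: Takai-type methylenation with CH2I2/Zn/Ti(OiPr)4 is selective for aldehydes over ketones and is not basic, so C1 becomes the vinyl group for ring B while the C8 ketone survives.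

Step 11
Reactants: 18 C8 ketone with C10 vinyl
Product: 20 C8 triethylsilyl ether (18 with C8–OTES cis to the C7–C11 bond), via lithium C8-alkoxide 19 (not isolated)
Conditions: L-Selectride, THF, −78 °C; then TESOTf, −78 → −40 °C
Reagents that add atoms: triethylsilyl trifluoromethanesulfonate CC[Si](CC)(CC)OS(=O)(=O)C(F)(F)F
Why: The bulky hydride should attack the C8 ketone from the equatorial direction next to the ring-fusion carbon C7, giving the axial alkoxide cis to the C7–C11 bond (the C8 configuration of the target), and silylation in the same pot prevents translactonisation to the 8,12-olide.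

Step 12
Reactants: 20 C8 triethylsilyl ether (imide)
Product: 21 S-ethyl thioester (20 with C3(=O)SEt in place of C3(=O)Xc)
Conditions: EtSH, n-BuLi, THF, 0 °C; AcOH quench
Reagents that add atoms: ethanethiol CCS
Why: Thiolate displacement of the oxazolidinone (standard cleavage of the auxiliary to a thioester) leaves the γ-lactone and the silyl ether untouched and returns auxiliary 7.

Step 13
Reactants: 21 S-ethyl thioester
Product: 22 vinyl ketone (21 with C3(=O)CH=CH2)
Conditions: CH2=CHSnBu3, Pd2(dba)3 (2.5 mol%), P(2-furyl)3, CuOP(O)Ph2 (1.5 equiv), THF, rt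
Reagents that add atoms: tributyl(vinyl)stannane C=C[Sn](CCCC)(CCCC)CCCC
Why: Liebeskind–Srogl-type Pd/Cu coupling of the thioester with the vinylstannane gives the vinyl ketone under neutral conditions, avoiding epimerisation at C4, β-elimination of the C5 ether and attack on the lactone.

Step 14
Reactants: 22 vinyl ketone
Product: 23 (3S)-allylic alcohol (22 with C3H(OH)CH=CH2)
Conditions: Zn(BH4)2, Et2O, −30 °C
Reagents that add atoms: none
Why: Chelation-controlled 1,2-reduction: zinc bridges the C3 carbonyl and the C15 PMB ether and hydride adds anti to the C5 branch of the chelate (the Felkin–Anh pathway gives the same sense), setting C3.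

Step 15
Reactants: 23 (3S)-allylic alcohol with C10 vinyl
Product: 24 inside–outside tricycle: rings A and B closed, C1=C2 alkene, C3–OH, C15–OPMB, C8–OTES, 6,12-lactone
Conditions: Hoveyda–Grubbs II (20 mol%, in portions), 1,4-benzoquinone (10 mol%), toluene (1 mM), 80–110 °C, argon sparge
Reagents that add atoms: none
Why: Ring-closing metathesis of the C10 vinyl and C3 vinyl groups forms the cis C1=C2 alkene of ring B; because the two arms are trans across the ether oxygen the product is necessarily the inside–outside bicycle, RCM is a reaction type known to close inside–outside bicyclo[4.4.1]undecenes, and loss of ethylene drives the closure.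

Step 16
Reactants: 24 inside–outside tricycle with C1=C2
Product: 25 1,2-dihydro tricycle (C1H2–C2H2)
Conditions: 2-nitrobenzenesulfonyl hydrazide, Et3N, CH2Cl2, rt
Reagents that add atoms: none
Why: Diimide generated from the sulfonyl hydrazide reduces the strained cis-disubstituted alkene by syn hydrogen transfer without touching the PMB ether or the lactone.

Step 17
Reactants: 25 1,2-dihydro tricycle
Product: 26 3,15-O-(4-methoxybenzylidene) acetal (six-membered acetal over O3 and O15, aryl equatorial)
Conditions: DDQ, 4 Å MS, CH2Cl2, 0 °C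
Reagents that add atoms: none
Why: Anhydrous DDQ oxidises the PMB ether to its oxocarbenium ion, which the neighbouring C3 hydroxyl traps as the p-methoxybenzylidene acetal, protecting the 3,15-diol in one step.

Step 18
Reactants: 26 3,15-O-(4-methoxybenzylidene) acetal
Product: 28 11-(dimethylaminomethyl) lactone, via lithium lactone enolate 27 (not isolated)
Conditions: LDA, THF, −78 °C; then CH2=NMe2+ I−, −78 °C → rt
Reagents that add atoms: N,N-dimethylmethyleneiminium iodide C=[N+](C)C.[I-]
Why: The lactone enolate (C11 is the only acidic site) undergoes a Mannich reaction with Eschenmoser's salt anti to the C7–C8 bond; the new C11 centre is removed in step 19.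

Step 19
Reactants: 28 11-(dimethylaminomethyl) lactone
Product: 30 α-methylene lactone (C11=C13), C8–OTES, via trimethylammonium iodide 29 (not isolated)
Conditions: MeI, MeOH, rt; then aq. NaHCO3, CH2Cl2
Reagents that add atoms: none
Why: N-Methylation and base-induced elimination of trimethylamine give the α-methylene lactone (Eschenmoser methylenation).

Step 20
Reactants: 30 α-methylene lactone, C8–OTES
Product: 31 C8 alcohol
Conditions: HF·pyridine, pyridine, THF, 0 °C
Reagents that add atoms: none
Why: Buffered HF·pyridine cleaves the triethylsilyl ether while the acetal and the α-methylene lactone survive.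

Step 21
Reactants: 31 C8 alcohol; 32 angelic acid
Product: 34 C8 angelate, via angelic trichlorobenzoic anhydride 33 (not isolated)
Conditions: 2,4,6-Cl3C6H2COCl, Et3N, toluene, rt; then 31, toluene, 80 °C
Reagents that add atoms: none
Why: Yamaguchi esterification through the mixed anhydride acylates the hindered C8 hydroxyl (the only free OH) and, run without DMAP, is known to keep the Z geometry of the angelate.

Step 22
Reactants: 34 C8 angelate (acetal)
Product: 35 3,15-diol (15-deacetyl target)
Conditions: AcOH/THF/H2O (3:1:1), 40 °C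
Reagents that add atoms: none
Why: Mild acid hydrolysis of the benzylidene acetal frees the 3,15-diol; the ester and lactone functions tolerate these conditions.

Step 23
Reactants: 35 3,15-diol
Product: 36 target CNP0277024.1
Conditions: AcCl, 2,4,6-collidine, CH2Cl2, −78 °C
Reagents that add atoms: acetyl chloride CC(=O)Cl
Why: Acetyl chloride with collidine at low temperature acetylates the primary C15 hydroxyl selectively over the hindered secondary C3 hydroxyl, giving the target.

**Compound list**

1 | (S)-5-(hydroxymethyl)furan-2(5H)-one | OC[C@H]1OC(=O)C=C1 | starting material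
2 | (S)-5-[(triethylsilyloxy)methyl]furan-2(5H)-one | CC[Si](CC)(CC)OC[C@H]1OC(=O)C=C1 | intermediate
3 | (4R,5S)-5-[(triethylsilyloxy)methyl]-4-vinyldihydrofuran-2(3H)-one | CC[Si](CC)(CC)OC[C@H]1OC(=O)C[C@@H]1C=C | intermediate
4 | alkoxydimethylsulfonium chloride of the C5 primary alcohol | C[S+](C)OC[C@H]1OC(=O)C[C@@H]1C=C.[Cl-] | intermediate
5 | (2S,3R)-5-oxo-3-vinyltetrahydrofuran-2-carbaldehyde | O=C[C@H]1OC(=O)C[C@@H]1C=C | intermediate
6 | 3-[(4-methoxybenzyl)oxy]propanoic acid | COc1ccc(COCCC(=O)O)cc1 | starting material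
7 | (R)-4-benzyloxazolidin-2-one | O=C1N[C@H](Cc2ccccc2)CO1 | starting material
8 | 3-[(4-methoxybenzyl)oxy]propanoic pivalic anhydride | COc1ccc(COCCC(=O)OC(=O)C(C)(C)C)cc1 | intermediate
9 | (R)-4-benzyl-3-{3-[(4-methoxybenzyl)oxy]propanoyl}oxazolidin-2-one | COc1ccc(COCCC(=O)N2C(=O)OC[C@H]2Cc2ccccc2)cc1 | intermediate
10 | Z-dibutylboron enolate of 9 | COc1ccc(COC/C=C(\OB(CCCC)CCCC)N2C(=O)OC[C@H]2Cc2ccccc2)cc1 | intermediate
11 | (R)-4-benzyl-3-[(2R,3R)-3-hydroxy-2-{[(4-methoxybenzyl)oxy]methyl}-3-[(2S,3R)-5-oxo-3-vinyltetrahydrofuran-2-yl]propanoyl]oxazolidin-2-one | O=C1C[C@H](C=C)[C@@H]([C@H](O)[C@@H](COCc2ccc(OC)cc2)C(=O)N2C(=O)OC[C@H]2Cc2ccccc2)O1 | intermediate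
12 | rac-2-methyl-2-vinyloxirane | CC1(C=C)CO1 | starting material
13 | C5–O–C10 ether: 11 with O5 carrying the (S)-1-hydroxy-2-methylbut-3-en-2-yl group | O=C1C[C@H](C=C)[C@@H]([C@H](O[C@](C)(CO)C=C)[C@@H](COCc2ccc(OC)cc2)C(=O)N2C(=O)OC[C@H]2Cc2ccccc2)O1 | intermediate
14 | ring-A oxepene: lactone trans-fused to O–C5–C6–C7–C8=C9–C10; C10 bears CH3 and CH2OH; C5 bears (R)-CH(CH2OPMB)C(=O)Xc | O=C1C[C@@H]2C=C[C@@](C)(CO)O[C@H]([C@@H](COCc3ccc(OC)cc3)C(=O)N3C(=O)OC[C@H]3Cc3ccccc3)[C@H]2O1 | intermediate
15 | bis-9-BBN adduct of 14 (C8–B and C1–O–B) | O=C1C[C@@H]2[C@@H](B3C4CCCC3CCC4)C[C@@](C)(COB3C4CCCC3CCC4)O[C@H]([C@@H](COCc3ccc(OC)cc3)C(=O)N3C(=O)OC[C@H]3Cc3ccccc3)[C@H]2O1 | intermediate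
16 | C1,C8-diol | O=C1C[C@@H]2[C@@H](O)C[C@@](C)(CO)O[C@H]([C@@H](COCc3ccc(OC)cc3)C(=O)N3C(=O)OC[C@H]3Cc3ccccc3)[C@H]2O1 | intermediate
17 | C8-keto C1-aldehyde | O=C1C[C@@H]2C(=O)C[C@@](C)(C=O)O[C@H]([C@@H](COCc3ccc(OC)cc3)C(=O)N3C(=O)OC[C@H]3Cc3ccccc3)[C@H]2O1 | intermediate
18 | C8 ketone with C10 vinyl | O=C1C[C@@H]2C(=O)C[C@@](C)(C=C)O[C@H]([C@@H](COCc3ccc(OC)cc3)C(=O)N3C(=O)OC[C@H]3Cc3ccccc3)[C@H]2O1 | intermediate
19 | lithium C8-alkoxide (O8 cis to C7–C11) | [Li+].O=C1C[C@@H]2[C@H]([O-])C[C@@](C)(C=C)O[C@H]([C@@H](COCc3ccc(OC)cc3)C(=O)N3C(=O)OC[C@H]3Cc3ccccc3)[C@H]2O1 | intermediate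
20 | C8 triethylsilyl ether (imide) | O=C1C[C@@H]2[C@H](O[Si](CC)(CC)CC)C[C@@](C)(C=C)O[C@H]([C@@H](COCc3ccc(OC)cc3)C(=O)N3C(=O)OC[C@H]3Cc3ccccc3)[C@H]2O1 | intermediate
21 | S-ethyl thioester | O=C1C[C@@H]2[C@H](O[Si](CC)(CC)CC)C[C@@](C)(C=C)O[C@H]([C@@H](COCc3ccc(OC)cc3)C(=O)SCC)[C@H]2O1 | intermediate
22 | vinyl ketone (C3=O) | O=C1C[C@@H]2[C@H](O[Si](CC)(CC)CC)C[C@@](C)(C=C)O[C@H]([C@@H](COCc3ccc(OC)cc3)C(=O)C=C)[C@H]2O1 | intermediate
23 | (3S)-allylic alcohol, RCM precursor | O=C1C[C@@H]2[C@H](O[Si](CC)(CC)CC)C[C@@](C)(C=C)O[C@H]([C@@H](COCc3ccc(OC)cc3)[C@@H](O)C=C)[C@H]2O1 | intermediate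
24 | inside–outside tricycle with C1=C2, C3–OH, C15–OPMB, C8–OTES | O=C1O[C@@H]2[C@@H]3O[C@](C)(C=C[C@H](O)[C@@H]3COCc4ccc(OC)cc4)C[C@@H](O[Si](CC)(CC)CC)[C@H]2C1 | intermediate
25 | 1,2-dihydro tricycle | O=C1O[C@@H]2[C@@H]3O[C@](C)(CC[C@H](O)[C@@H]3COCc4ccc(OC)cc4)C[C@@H](O[Si](CC)(CC)CC)[C@H]2C1 | intermediate
26 | 3,15-O-(4-methoxybenzylidene) acetal | O=C1O[C@@H]2[C@@H]3O[C@](C)(CC[C@@H]4O[C@H](c5ccc(OC)cc5)OC[C@H]34)C[C@@H](O[Si](CC)(CC)CC)[C@H]2C1 | intermediate
27 | lithium lactone enolate of 26 | [Li]OC=1O[C@@H]2[C@@H]3O[C@](C)(CC[C@@H]4O[C@H](c5ccc(OC)cc5)OC[C@H]34)C[C@@H](O[Si](CC)(CC)CC)[C@H]2C=1 | intermediate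
28 | 11-(dimethylaminomethyl) lactone | CN(C)C[C@@H]1C(=O)O[C@@H]2[C@@H]3O[C@](C)(CC[C@@H]4O[C@H](c5ccc(OC)cc5)OC[C@H]34)C[C@@H](O[Si](CC)(CC)CC)[C@@H]12 | intermediate
29 | trimethylammonium iodide of 28 | C[N+](C)(C)C[C@@H]1C(=O)O[C@@H]2[C@@H]3O[C@](C)(CC[C@@H]4O[C@H](c5ccc(OC)cc5)OC[C@H]34)C[C@@H](O[Si](CC)(CC)CC)[C@@H]12.[I-] | intermediate
30 | α-methylene lactone, C8–OTES, 3,15-acetal | C=C1C(=O)O[C@@H]2[C@@H]3O[C@](C)(CC[C@@H]4O[C@H](c5ccc(OC)cc5)OC[C@H]34)C[C@@H](O[Si](CC)(CC)CC)[C@@H]12 | intermediate
31 | C8 alcohol, 3,15-acetal | C=C1C(=O)O[C@@H]2[C@@H]3O[C@](C)(CC[C@@H]4O[C@H](c5ccc(OC)cc5)OC[C@H]34)C[C@@H](O)[C@@H]12 | intermediate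
32 | angelic acid, (Z)-2-methylbut-2-enoic acid | C/C=C(/C)C(=O)O | starting material
33 | angelic 2,4,6-trichlorobenzoic anhydride | C/C=C(/C)C(=O)OC(=O)c1c(Cl)cc(Cl)cc1Cl | intermediate
34 | C8 angelate, 3,15-acetal | C=C1C(=O)O[C@@H]2[C@@H]3O[C@](C)(CC[C@@H]4O[C@H](c5ccc(OC)cc5)OC[C@H]34)C[C@@H](OC(=O)/C(C)=C\C)[C@@H]12 | intermediate
35 | 3,15-diol (15-deacetyl target) | C=C1C(=O)O[C@@H]2[C@@H]3O[C@](C)(CC[C@H](O)[C@@H]3CO)C[C@@H](OC(=O)/C(C)=C\C)[C@@H]12 | intermediate
36 | CNP0277024.1 | C=C1C(=O)O[C@@H]2[C@@H]3O[C@](C)(CC[C@H](O)[C@@H]3COC(C)=O)C[C@@H](OC(=O)/C(C)=C\C)[C@@H]12 | target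

**Count**

Total steps: 23. Longest linear sequence: 22 (steps 1–3 and 5–23; step 4 prepares the imide in parallel).

**Steps most likely to fail**

Step 6. The hindered secondary C5 hydroxyl may fail to intercept the π-allyl complex, so that the epoxide oligomerises or the primary hydroxyl of the product is etherified further; a mismatch between ligand and substrate could also erode selectivity at C10. The fallback sets out from 11 and gives up catalyst control. Compound 11 and 12 would be treated with catalytic BF3·OEt2 in CH2Cl2 at −78 °C, an SN1-type opening of the epoxide at its tertiary allylic carbon. This should give 13 together with the C10-epimeric ether F1; the two would be separated by chromatography and the route rejoined at 13.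

Step 15. Closure of the strained inside–outside ring may lose out to intermolecular metathesis of the accessible C3 allyl arm (oligomers), or the strained alkene may re-open. The fallback sets out from 22 and moves the closure one step earlier. RCM of enone 22 should give the cyclic enone F2, whose conjugated, electron-poor C1=C2 bond is a poor partner for ring-opening. Luche reduction (NaBH4, CeCl3, MeOH, −78 °C), with hydride entering opposite the C4 CH2OPMB group, would then set C3 on the ring and return the route at 24.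

Step 8. Hydroboration may be poorly regioselective (boron also at C9, since the inductive pull of the allylic ether oxygen opposes the steric bias) or too slow on the hindered ring alkene. The fallback sets out from 14 and places the oxygen by a Wacker-type oxidation, in which the same inductive effect directs water to the distal carbon C8. TBDPSCl and imidazole would give the C1 silyl ether F3; Pd(OAc)2 (cat.), benzoquinone and HBF4 in DMA/MeCN/H2O would give the C8 ketone F4; HF·pyridine would give the hydroxy ketone F5; Dess–Martin oxidation returns the route at 17.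

Further compounds
F1 | step 6 | C10-epimeric ether (C10 epimer of 13) | O=C1C[C@H](C=C)[C@@H]([C@H](O[C@@](C)(CO)C=C)[C@@H](COCc2ccc(OC)cc2)C(=O)N2C(=O)OC[C@H]2Cc2ccccc2)O1
F2 | step 15 | cyclic enone (24 with C3=O) | O=C1O[C@@H]2[C@@H]3O[C@](C)(C=CC(=O)[C@@H]3COCc4ccc(OC)cc4)C[C@@H](O[Si](CC)(CC)CC)[C@H]2C1
F3 | step 8 | C1 tert-butyldiphenylsilyl ether of 14 | O=C1C[C@@H]2C=C[C@@](C)(CO[Si](c3ccccc3)(c3ccccc3)C(C)(C)C)O[C@H]([C@@H](COCc3ccc(OC)cc3)C(=O)N3C(=O)OC[C@H]3Cc3ccccc3)[C@H]2O1
F4 | step 8 | C8 ketone, C1 silyl ether | O=C1C[C@@H]2C(=O)C[C@@](C)(CO[Si](c3ccccc3)(c3ccccc3)C(C)(C)C)O[C@H]([C@@H](COCc3ccc(OC)cc3)C(=O)N3C(=O)OC[C@H]3Cc3ccccc3)[C@H]2O1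
F5 | step 8 | C8 ketone, C1 alcohol | O=C1C[C@@H]2C(=O)C[C@@](C)(CO)O[C@H]([C@@H](COCc3ccc(OC)cc3)C(=O)N3C(=O)OC[C@H]3Cc3ccccc3)[C@H]2O1
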